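**Plan**

1. Retrosynthesis: the silyl ether on the 4'-phenol goes last. The dihydrofuran ring is then cut at C2–C3 and C2–O1 (a [4+1] disconnection) and, in the same operation, at the exocyclic CH2–C3 bond. This leaves an aryloxymethyl carbanion (from eugenol), an O-Boc salicylaldehyde whose formyl carbon is C3 (from eugenol), and a chiral benzylsulfonium ylide carrying C2 (from vanillin).
2. Enabling feature: O1–C7a–C3a–C3 of the dihydrobenzofuran is an ortho-hydroxybenzyl array on the 5-allyl-7-methoxy arene, i.e. a latent o-quinone methide with C3 as its exocyclic carbon.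
3. Forward order: CH2–C3 is made first by 1,2-addition; an O→O Boc shift and loss of tert-butyl carbonate unveil the o-quinone methide in the same flask; the ylide then forms C3–C2 and O1–C2. The only non-aromatic ring therefore arises last, in the key step; all three arenes are bought.
4. Stereochemistry: C2 comes from the ylide face fixed by (2S,5S)-2,5-dimethylthiolane (from (2R,5R)-hexane-2,5-diol by double inversion); C3 comes from the trans-selective annulation. The final desilylation touches neither centre.

Key step: step 10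

Assumption: the C2-symmetric thiolanium benzylide is taken to present to the o-quinone methide the same face it presents to aldehydes, which points to the (2S,5S)-sulfide for the (2S,3R) product; if a model run showed the opposite sense, the (2R,5R)-sulfide from (2S,5S)-hexane-2,5-diol would be used with no other change.

**Route**

Step 1
Reactants: 1 eugenol (4-allyl-2-methoxyphenol)
Product: 2 5-allyl-2-hydroxy-3-methoxybenzaldehyde
Conditions: MgCl2, Et3N, (CH2O)n, MeCN, reflux; aq. HCl work-up
Reagents that add atoms: paraformaldehyde (as formaldehyde), C=O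
Why: In this Casnati–Skattebøl ortho-formylation the magnesium phenoxide directs formaldehyde to the only free ortho position and a second formaldehyde oxidizes the hydroxymethyl intermediate, so the allyl group should be untouched.

Step 2
Reactants: 2 5-allyl-2-hydroxy-3-methoxybenzaldehyde
Product: 3 4-allyl-2-formyl-6-methoxyphenyl tert-butyl carbonate
Conditions: Boc2O, DMAP (cat.), CH2Cl2, rt
Reagents that add atoms: di-tert-butyl dicarbonate, CC(C)(C)OC(=O)OC(=O)OC(C)(C)C
Why: DMAP-catalysed O-acylation of the phenol installs the carbonate that later serves as the migrating trigger for o-quinone methide formation.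

Step 3
Reactants: 1 eugenol; 4 tributyl(iodomethyl)stannane
Product: 5 tributyl[(4-allyl-2-methoxyphenoxy)methyl]stannane
Conditions: K2CO3, DMF, rt
Reagents that add atoms: none
Why: Williamson etherification of the phenoxide with the primary iodide should give the α-stannyl ether, a bench-stable precursor of the aryloxymethyl carbanion, under conditions too mild to isomerize the allyl group.

Step 4
Reactants: 6 (2R,5R)-hexane-2,5-diol
Product: 7 (2R,5R)-hexane-2,5-diyl dimethanesulfonate
Conditions: MsCl, Et3N, CH2Cl2, 0 °C
Reagents that add atoms: methanesulfonyl chloride, CS(=O)(=O)Cl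
Why: O-Sulfonylation of both secondary alcohols proceeds with retention at carbon and activates them for displacement.

Step 5
Reactants: 7 (2R,5R)-hexane-2,5-diyl dimethanesulfonate
Product: 8 (2S,5S)-2,5-dimethylthiolane
Conditions: Na2S·9H2O, EtOH, rt
Reagents that add atoms: sodium sulfide, [Na+].[Na+].[S-2]
Why: Double SN2 displacement by sulfide inverts both centres and closes the five-membered ring, giving the C2-symmetric (2S,5S) sulfide.

Step 6
Reactants: 9 vanillin (4-hydroxy-3-methoxybenzaldehyde)
Product: 10 3-methoxy-4-(triisopropylsilyloxy)benzaldehyde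
Conditions: TIPSCl, imidazole, DMF, rt
Reagents that add atoms: chlorotriisopropylsilane, CC(C)[Si](Cl)(C(C)C)C(C)C
Why: Silylation of the phenol gives a bulky aryl silyl ether that should survive hydride, ylide formation and organometallic conditions and is removed by fluoride.

Step 7
Reactants: 10 3-methoxy-4-(triisopropylsilyloxy)benzaldehyde
Product: 11 [3-methoxy-4-(triisopropylsilyloxy)phenyl]methanol
Conditions: NaBH4, MeOH, 0 °C
Reagents that add atoms: none
Why: Borohydride reduction of the aryl aldehyde to the benzylic alcohol is chemoselective in the presence of the silyl ether.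

Step 8
Reactants: 11 [3-methoxy-4-(triisopropylsilyloxy)phenyl]methanol
Product: 12 [4-(bromomethyl)-2-methoxyphenoxy]triisopropylsilane
Conditions: CBr4, PPh3, CH2Cl2, 0 °C
Reagents that add atoms: carbon tetrabromide, BrC(Br)(Br)Br
Why: The Appel reaction converts the benzylic alcohol to the bromide under neutral conditions that spare the silyl ether.

Step 9
Reactants: 12 [4-(bromomethyl)-2-methoxyphenoxy]triisopropylsilane; 8 (2S,5S)-2,5-dimethylthiolane
Product: 13 (2S,5S)-1-[3-methoxy-4-(triisopropylsilyloxy)benzyl]-2,5-dimethylthiolan-1-ium tetrafluoroborate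
Conditions: NaBF4, acetone, rt
Reagents that add atoms: sodium tetrafluoroborate, [Na+].F[B-](F)(F)F
Why: S-Alkylation of the sulfide by the activated benzylic bromide, driven by precipitation of sodium bromide and pairing with a non-nucleophilic anion, should give the sulfonium salt; sulfur is not a stereocentre because the two ring carbons are homotopic.

Step 10
Reactants: 5 tributyl[(4-allyl-2-methoxyphenoxy)methyl]stannane; 3 4-allyl-2-formyl-6-methoxyphenyl tert-butyl carbonate; 13 (2S,5S)-1-[3-methoxy-4-(triisopropylsilyloxy)benzyl]-2,5-dimethylthiolan-1-ium tetrafluoroborate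
Product: 20 (2S,3R)-5-allyl-3-[(4-allyl-2-methoxyphenoxy)methyl]-7-methoxy-2-[3-methoxy-4-(triisopropylsilyloxy)phenyl]-2,3-dihydrobenzofuran, via aryloxymethyllithium 14 (not isolated), via lithium alkoxide adduct 15 (not isolated), via lithium phenoxide benzylic carbonate 16 (not isolated), via sulfonium benzylide 17 (not isolated), via o-quinone methide 18 (not isolated), via phenoxide sulfonium betaine 19 (not isolated)
Conditions: 5, n-BuLi (1.0 equiv), THF, −78 °C; then 3, −78 °C; then ylide from 13 and KHMDS (THF, −78 °C, second flask); MgBr2·OEt2, −78 → −20 °C; aq. NH4Cl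
Reagents that add atoms: none
Why: Proposed new method: the organolithium from tin–lithium exchange adds to the formyl carbon (the future C3) faster than to the carbonate, the resulting alkoxide takes over the Boc group from the neighbouring phenol oxygen, and magnesium-assisted loss of tert-butyl carbonate from the phenoxide unveils the o-quinone methide spanning O1–C7a–C3a–C3, which the benzylide attacks at C3 before the phenoxide expels the sulfide. The closest known reaction types are the low-temperature anionic o-quinone methide cascade of O-Boc salicylaldehydes with two different organometallics, the [4+1] annulation of o-quinone methides with achiral benzylsulfonium ylides to trans-2-aryl-2,3-dihydrobenzofurans, and the chiral-thiolane benzylide epoxidation of aldehydes (Corey–Chaykovsky type). The furan ring closes by 5-exo-tet O-alkylation of the phenoxide at the sulfonium-bearing carbon, with inversion there. C2 is controlled by the C2-symmetric (2S,5S)-thiolanium group, whose methyl groups leave one ylide face open, and C3 follows from the anti approach that places the 2-aryl and 3-aryloxymethyl groups trans. The step needs 1,2-addition to be complete before any ylide is present and conjugate capture by the ylide instead of by a second organolithium; the ortho O-Boc relay (the lithium phenoxide should persist at −78 °C until MgBr2 is added) and the 1:1 organolithium stoichiometry are meant to secure this.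

Step 11
Reactants: 20 (2S,3R)-5-allyl-3-[(4-allyl-2-methoxyphenoxy)methyl]-7-methoxy-2-[3-methoxy-4-(triisopropylsilyloxy)phenyl]-2,3-dihydrobenzofuran
Product: 21 4-[(2S,3R)-5-allyl-3-[(4-allyl-2-methoxyphenoxy)methyl]-7-methoxy-2,3-dihydrobenzofuran-2-yl]-2-methoxyphenol (CNP0138854.1)
Conditions: TBAF, AcOH, THF, 0 °C
Reagents that add atoms: none
Why: Fluoride cleaves the aryl silyl ether and acetic acid buffers the liberated phenoxide, so the benzylic C2–O1 bond, C3 and both allyl groups should remain untouched.

**Compound list**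

1 | eugenol (4-allyl-2-methoxyphenol) | C=CCc1ccc(O)c(OC)c1 | starting material
2 | 5-allyl-2-hydroxy-3-methoxybenzaldehyde | O=Cc1cc(CC=C)cc(OC)c1O | intermediate
3 | 4-allyl-2-formyl-6-methoxyphenyl tert-butyl carbonate | O=Cc1cc(CC=C)cc(OC)c1OC(=O)OC(C)(C)C | intermediate
4 | tributyl(iodomethyl)stannane | CCCC[Sn](CI)(CCCC)CCCC | starting material
5 | tributyl[(4-allyl-2-methoxyphenoxy)methyl]stannane | C=CCc1ccc(OC[Sn](CCCC)(CCCC)CCCC)c(OC)c1 | intermediate
6 | (2R,5R)-hexane-2,5-diol | C[C@@H](O)CC[C@@H](C)O | starting material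
7 | (2R,5R)-hexane-2,5-diyl dimethanesulfonate | C[C@@H](OS(C)(=O)=O)CC[C@@H](C)OS(C)(=O)=O | intermediate
8 | (2S,5S)-2,5-dimethylthiolane | C[C@H]1CC[C@H](C)S1 | intermediate
9 | vanillin (4-hydroxy-3-methoxybenzaldehyde) | O=Cc1ccc(O)c(OC)c1 | starting material
10 | 3-methoxy-4-(triisopropylsilyloxy)benzaldehyde | O=Cc1ccc(O[Si](C(C)C)(C(C)C)C(C)C)c(OC)c1 | intermediate
11 | [3-methoxy-4-(triisopropylsilyloxy)phenyl]methanol | OCc1ccc(O[Si](C(C)C)(C(C)C)C(C)C)c(OC)c1 | intermediate
12 | [4-(bromomethyl)-2-methoxyphenoxy]triisopropylsilane | BrCc1ccc(O[Si](C(C)C)(C(C)C)C(C)C)c(OC)c1 | intermediate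
13 | (2S,5S)-1-[3-methoxy-4-(triisopropylsilyloxy)benzyl]-2,5-dimethylthiolan-1-ium tetrafluoroborate | C[C@H]1CC[C@H](C)[S+]1Cc1ccc(O[Si](C(C)C)(C(C)C)C(C)C)c(OC)c1.F[B-](F)(F)F | intermediate
14 | [(4-allyl-2-methoxyphenoxy)methyl]lithium | C=CCc1ccc(OC[Li])c(OC)c1 | intermediate
15 | lithium 2-(4-allyl-2-methoxyphenoxy)-1-[5-allyl-2-(tert-butoxycarbonyloxy)-3-methoxyphenyl]ethanolate (racemic at the carbinol carbon) | C=CCc1ccc(OCC([O-])c2cc(CC=C)cc(OC)c2OC(=O)OC(C)(C)C)c(OC)c1.[Li+] | intermediate
16 | lithium 4-allyl-2-[2-(4-allyl-2-methoxyphenoxy)-1-(tert-butoxycarbonyloxy)ethyl]-6-methoxyphenolate (racemic) | C=CCc1ccc(OCC(OC(=O)OC(C)(C)C)c2cc(CC=C)cc(OC)c2[O-])c(OC)c1.[Li+] | intermediate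
17 | (2S,5S)-2,5-dimethylthiolan-1-ium-1-yl [3-methoxy-4-(triisopropylsilyloxy)phenyl]methanide (sulfonium benzylide) | C[C@H]1CC[C@H](C)[S+]1[CH-]c1ccc(O[Si](C(C)C)(C(C)C)C(C)C)c(OC)c1 | intermediate
18 | 4-allyl-6-[2-(4-allyl-2-methoxyphenoxy)ethylidene]-2-methoxycyclohexa-2,4-dien-1-one (o-quinone methide) | C=CCc1ccc(OCC=C2C=C(CC=C)C=C(OC)C2=O)c(OC)c1 | intermediate
19 | betaine: 4-allyl-2-[(1R,2R)-3-(4-allyl-2-methoxyphenoxy)-1-[(2S,5S)-2,5-dimethylthiolan-1-ium-1-yl]-1-[3-methoxy-4-(triisopropylsilyloxy)phenyl]propan-2-yl]-6-methoxyphenolate | C=CCc1ccc(OC[C@@H](c2cc(CC=C)cc(OC)c2[O-])[C@@H]([S+]2[C@@H](C)CC[C@@H]2C)c2ccc(O[Si](C(C)C)(C(C)C)C(C)C)c(OC)c2)c(OC)c1 | intermediate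
20 | (2S,3R)-5-allyl-3-[(4-allyl-2-methoxyphenoxy)methyl]-7-methoxy-2-[3-methoxy-4-(triisopropylsilyloxy)phenyl]-2,3-dihydrobenzofuran (trans) | C=CCc1ccc(OC[C@H]2c3cc(CC=C)cc(OC)c3O[C@@H]2c2ccc(O[Si](C(C)C)(C(C)C)C(C)C)c(OC)c2)c(OC)c1 | intermediate
21 | 4-[(2S,3R)-5-allyl-3-[(4-allyl-2-methoxyphenoxy)methyl]-7-methoxy-2,3-dihydrobenzofuran-2-yl]-2-methoxyphenol (trans) | C=CCc1ccc(OC[C@H]2c3cc(CC=C)cc(OC)c3O[C@@H]2c2ccc(O)c(OC)c2)c(OC)c1 | target

**Step count**

Total steps: 11. Longest linear sequence: 6 steps (9 → 10 → 11 → 12 → 13 → 20 → 21).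

**Steps most likely to fail**

Step 10 (carries the label). Three processes threaten it:
- proton transfer from a benzylic-allylic CH2 to the organolithium, which would isomerize an allyl group;
- decay of the o-quinone methide (tautomerization to the aryl vinyl ether or dimerization) before the ylide captures it;
- insufficient facial discrimination by the thiolanium ylide at the flat o-quinone methide.

The fallback uses known chemistry, sets out from 5 and 3, and returns at 20. Stannane 5 is lithiated as before and added to 3, but the mixture is quenched at −78 °C with acetic acid to isolate tert-butyl 2-(4-allyl-2-methoxyphenoxy)-1-(5-allyl-2-hydroxy-3-methoxyphenyl)ethyl carbonate F1. Sodium p-toluenesulfinate with K2CO3 in aqueous MeCN converts this, through the o-quinone methide, into the bench-stable sulfone 4-allyl-2-[2-(4-allyl-2-methoxyphenoxy)-1-tosylethyl]-6-methoxyphenol F2. Bromide 12, tetrahydrothiophene and NaBF4 give the achiral salt 1-[3-methoxy-4-(triisopropylsilyloxy)benzyl]thiolan-1-ium tetrafluoroborate F3. F2 and F3 with Cs2CO3 in CH2Cl2 at room temperature should undergo the established base-mediated [4+1] annulation to the racemic trans-dihydrobenzofuran, i.e. 20 together with its (2R,3S) enantiomer F4. Preparative HPLC on a chiral stationary phase then delivers 20.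

Step 9. Ionization of the electron-rich benzylic bromide (solvolysis, oligomerization) may outrun the slow S-alkylation of the hindered sulfide. The fallback sets out from alcohol 11, bypasses bromide 12, and returns at 13. Alcohol 11 and sulfide 8 are treated with TfOH in CH2Cl2 at −40 °C, so that the benzylic cation formed reversibly from the alcohol is trapped by the sulfide under thermodynamic control. This should give (2S,5S)-1-[3-methoxy-4-(triisopropylsilyloxy)benzyl]-2,5-dimethylthiolan-1-ium trifluoromethanesulfonate F5. Washing a CH2Cl2 solution of F5 with aqueous NaBF4 exchanges the anion and gives 13.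

Step 1. Incomplete ortho-formylation, or condensation of the hydroxymethyl intermediate with a second phenol to a diarylmethane, may limit the yield. The fallback sets out from 1 and returns at 2. Eugenol, phenylboronic acid and paraformaldehyde (cat. propionic acid, toluene, reflux with water removal) give the ortho-specific cyclic boronate 6-allyl-8-methoxy-2-phenyl-4H-1,3,2-benzodioxaborinine F6. Aqueous H2O2 in THF releases 4-allyl-2-(hydroxymethyl)-6-methoxyphenol F7. MnO2 in CHCl3 oxidizes the benzylic alcohol of F7 to aldehyde 2.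

**Further compounds**

F1 | step 10 | tert-butyl 2-(4-allyl-2-methoxyphenoxy)-1-(5-allyl-2-hydroxy-3-methoxyphenyl)ethyl carbonate (racemic) | C=CCc1ccc(OCC(OC(=O)OC(C)(C)C)c2cc(CC=C)cc(OC)c2O)c(OC)c1
F2 | step 10 | 4-allyl-2-[2-(4-allyl-2-methoxyphenoxy)-1-tosylethyl]-6-methoxyphenol (racemic) | C=CCc1ccc(OCC(c2cc(CC=C)cc(OC)c2O)S(=O)(=O)c2ccc(C)cc2)c(OC)c1
F3 | step 10 | 1-[3-methoxy-4-(triisopropylsilyloxy)benzyl]thiolan-1-ium tetrafluoroborate | COc1cc(C[S+]2CCCC2)ccc1O[Si](C(C)C)(C(C)C)C(C)C.F[B-](F)(F)F
F4 | step 10 | (2R,3S)-5-allyl-3-[(4-allyl-2-methoxyphenoxy)methyl]-7-methoxy-2-[3-methoxy-4-(triisopropylsilyloxy)phenyl]-2,3-dihydrobenzofuran (enantiomer of 20) | C=CCc1ccc(OC[C@@H]2c3cc(CC=C)cc(OC)c3O[C@H]2c2ccc(O[Si](C(C)C)(C(C)C)C(C)C)c(OC)c2)c(OC)c1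
F5 | step 9 | (2S,5S)-1-[3-methoxy-4-(triisopropylsilyloxy)benzyl]-2,5-dimethylthiolan-1-ium trifluoromethanesulfonate | C[C@H]1CC[C@H](C)[S+]1Cc1ccc(O[Si](C(C)C)(C(C)C)C(C)C)c(OC)c1.[O-]S(=O)(=O)C(F)(F)F
F6 | step 1 | 6-allyl-8-methoxy-2-phenyl-4H-1,3,2-benzodioxaborinine | C=CCc1cc2COB(c3ccccc3)Oc2c(OC)c1
F7 | step 1 | 4-allyl-2-(hydroxymethyl)-6-methoxyphenol | C=CCc1cc(CO)c(O)c(OC)c1
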